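**Retrosynthetic overview**
- The C6 side chain and the 7-OH come last, from double methyl addition to a 6,7-fused dihydrocoumarin, which is made from a 6-formylisoflavone by reductive Meldrum's acid homologation.
- Key disconnection: the pyranone C-ring (O1–C2 and C4–C4a) is cut to C2v-symmetric 2,4,6-trihydroxybenzaldehyde and a 3-(methoxymethylene)benzofuranone that carries the B-ring plus C2, C3 and C4. Closure on either equivalent ortho carbon breaks the symmetry and can only give the 6-substituted 5,7-dihydroxy pattern; the lactone opening frees the 2'-OH.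
- The benzofuranone comes from a non-aromatic pyrano-cyclohexenone by α'-aldol with ethyl glyoxylate and isoaromatization, so the B-ring pattern is fixed without a regiochemical choice.
- The pyrano-cyclohexenone comes from cyclohexane-1,3-dione and prenal.
- Ring order: dimethylpyran → B-ring benzene (aromatization) → γ-lactone (temporary) → chromone C-ring → δ-lactone (temporary, opened last).

Assumption: the target SMILES has no stereocentre, so "single enantiomer" is read as the achiral compound as drawn; the only stereo-element is the ring-locked chromene alkene.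

**Step 1**
Reactants: 1 cyclohexane-1,3-dione; 2 3-methylbut-2-enal (prenal)
Product: 4 2,2-dimethyl-7,8-dihydro-2H-chromen-5(6H)-one, via oxatriene 3 (not isolated)
Conditions: EDDA (10 mol%), MeOH, 65 °C
Reagents that add atoms: none
Why: Knoevenagel condensation followed by 6π-oxa-electrocyclization of the 1-oxatriene (formal [3+3] annulation), well known for cyclic 1,3-diones; the symmetric dione can give only one product and no stereocentre is formed.

**Step 2**
Reactants: 4 2,2-dimethyl-7,8-dihydro-2H-chromen-5(6H)-one; 5 ethyl glyoxylate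
Product: 6 ethyl 2-(2,2-dimethyl-5-oxo-5,6,7,8-tetrahydro-2H-chromen-6-yl)-2-hydroxyacetate
Conditions: LDA (1.1 equiv), THF, −78 °C; then 5; then AcOH
Reagents that add atoms: none
Why: kinetic α'-deprotonation of the vinylogous ester (Stork–Danheiser regioselectivity) and aldol addition to the reactive glyoxylate aldehyde; the two new stereocentres form as a racemic diastereomer mixture, which is harmless because both are destroyed in step 3.

**Step 3**
Reactants: 6 ethyl 2-(2,2-dimethyl-5-oxo-5,6,7,8-tetrahydro-2H-chromen-6-yl)-2-hydroxyacetate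
Product: 9 7,7-dimethyl-3H-furo[2,3-f]chromen-2(7H)-one, via alkylidene ester 7 (not isolated), via phenol ester 8 (not isolated)
Conditions: TsOH·H2O (10 mol%), toluene, reflux, Dean–Stark
Reagents that add atoms: none
Why: acid-catalysed aldol dehydration gives the exocyclic enone, which tautomerizes to the phenol (isoaromatization of a 6-alkylidenecyclohex-2-enone, driven by aromatic stabilization), and the new phenol lactonizes onto the ethyl ester to the benzofuran-2(3H)-one; the dimethylchromene tolerates catalytic TsOH in hot toluene, the conditions under which such chromenes are routinely made.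

**Step 4**
Reactants: 9 7,7-dimethyl-3H-furo[2,3-f]chromen-2(7H)-one
Product: 10 (3E)-3-(methoxymethylidene)-7,7-dimethyl-3H-furo[2,3-f]chromen-2(7H)-one
Conditions: HC(OMe)3, Ac2O, 100 °C
Reagents that add atoms: trimethyl orthoformate, COC(OC)OC
Why: alkoxymethylenation of the acidic lactone CH2 with orthoformate and acetic anhydride, the known process reaction that turns benzofuran-2(3H)-one into (E)-3-(methoxymethylene)benzofuran-2(3H)-one; no free OH is present to be acetylated.

**Step 5**
Reactants: 10 (3E)-3-(methoxymethylidene)-7,7-dimethyl-3H-furo[2,3-f]chromen-2(7H)-one; 11 2,4,6-trihydroxybenzaldehyde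
Product: 13 5,7-dihydroxy-3-(5-hydroxy-2,2-dimethyl-2H-chromen-6-yl)-4-oxo-4H-chromene-6-carbaldehyde, via aryl vinyl ether 12 (not isolated)
Conditions: Et3N, 4 Å MS, MeCN, 25 °C; then MgCl2, 80 °C
Reagents that add atoms: none
Why: Proposed new method: key step, in which the 4-OH of 11 (the only non-chelated and most acidic hydroxyl) displaces methoxide from the vinylogous carbonate 10 by addition–elimination to give 12, whose magnesium phenolate then delivers the aryl-lactone carbonyl to the equivalent ortho carbon C3/C5 through a six-membered chelated transition state (anionic Fries-type C-acylation) that releases the B-ring 2'-phenoxide and breaks the C2v symmetry of 11 with only one possible regiochemical outcome (6-formyl, never 8-substituted); the closest known reaction types are the aryloxyacrylate (Simonis-type) chromone synthesis and the ortho-selective acylation and formylation of magnesium phenolates (Sartori–Casnati and Skattebøl type).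

**Step 6**
Reactants: 13 5,7-dihydroxy-3-(5-hydroxy-2,2-dimethyl-2H-chromen-6-yl)-4-oxo-4H-chromene-6-carbaldehyde; 14 Meldrum's acid
Product: 18 5-hydroxy-7-(5-hydroxy-2,2-dimethyl-2H-chromen-6-yl)-3,4-dihydro-2H,6H-pyrano[3,2-g]chromene-2,6-dione, via arylidene Meldrum's acid 15 (not isolated), via benzyl Meldrum's acid 16 (not isolated), via lactone acid 17 (not isolated)
Conditions: Hantzsch ester (1.2 equiv), L-proline (10 mol%), EtOH, 25 °C; then pyridine, 100 °C
Reagents that add atoms: none
Why: three-component reductive alkylation (Knoevenagel condensation, then Hantzsch-ester transfer hydrogenation of the arylidene Meldrum's acid), followed on heating by lactonization of the non-chelated 7-OH with loss of acetone and decarboxylation, the known way from salicylaldehydes to 3,4-dihydrocoumarins; the chromene and chromone alkenes are not reduced by the Hantzsch ester and the transient stereocentre of 17 is lost on decarboxylation.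

**Step 7**
Reactants: 18 5-hydroxy-7-(5-hydroxy-2,2-dimethyl-2H-chromen-6-yl)-3,4-dihydro-2H,6H-pyrano[3,2-g]chromene-2,6-dione
Product: 20 Kanzonol T, via methyl ketone 19 (not isolated)
Conditions: MeMgBr (6 equiv), THF, −40 → 0 °C; then H2O
Reagents that add atoms: methylmagnesium bromide, C[Mg]Br
Why: Grignard double addition to an aryl (phenolic) lactone, which is far more electrophilic than the chromone carbonyl held as a magnesium 5-phenoxide chelate, so the lactone opens to the tertiary alcohol and frees the 7-OH in one operation; no stereocentre is formed.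

**Compound list**
1 | cyclohexane-1,3-dione | O=C1CCCC(=O)C1 | starting material
2 | 3-methylbut-2-enal (prenal) | CC(C)=CC=O | starting material
3 | 2-(3-methylbut-2-en-1-ylidene)cyclohexane-1,3-dione (oxatriene, not isolated) | CC(C)=CC=C1C(=O)CCCC1=O | intermediate
4 | 2,2-dimethyl-7,8-dihydro-2H-chromen-5(6H)-one | CC1(C)C=CC2=C(CCCC2=O)O1 | intermediate
5 | ethyl glyoxylate | CCOC(=O)C=O | starting material
6 | ethyl 2-(2,2-dimethyl-5-oxo-5,6,7,8-tetrahydro-2H-chromen-6-yl)-2-hydroxyacetate (racemic diastereomer mixture) | CCOC(=O)C(O)C1CCC2=C(C=CC(C)(C)O2)C1=O | intermediate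
7 | ethyl (2E)-2-(2,2-dimethyl-5-oxo-7,8-dihydro-2H-chromen-6(5H)-ylidene)acetate (not isolated) | CCOC(=O)/C=C1/C(=O)C2=C(CC1)OC(C)(C)C=C2 | intermediate
8 | ethyl 2-(5-hydroxy-2,2-dimethyl-2H-chromen-6-yl)acetate (not isolated) | CCOC(=O)Cc1ccc2OC(C)(C)C=Cc2c1O | intermediate
9 | 7,7-dimethyl-3H-furo[2,3-f]chromen-2(7H)-one (γ-lactone of (5-hydroxy-2,2-dimethyl-2H-chromen-6-yl)acetic acid) | O=C1Cc2ccc3OC(C)(C)C=Cc3c2O1 | intermediate
10 | (3E)-3-(methoxymethylidene)-7,7-dimethyl-3H-furo[2,3-f]chromen-2(7H)-one | CO/C=C1/C(=O)Oc2c1ccc1OC(C)(C)C=Cc21 | intermediate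
11 | 2,4,6-trihydroxybenzaldehyde | O=Cc1c(O)cc(O)cc1O | starting material
12 | 3-[(4-formyl-3,5-dihydroxyphenoxy)methylidene]-7,7-dimethyl-3H-furo[2,3-f]chromen-2(7H)-one (E/Z mixture, equilibrating, not isolated) | O=Cc1c(O)cc(OC=C2C(=O)Oc3c2ccc2OC(C)(C)C=Cc32)cc1O | intermediate
13 | 5,7-dihydroxy-3-(5-hydroxy-2,2-dimethyl-2H-chromen-6-yl)-4-oxo-4H-chromene-6-carbaldehyde | O=Cc1c(O)cc2occ(-c3ccc4OC(C)(C)C=Cc4c3O)c(=O)c2c1O | intermediate
14 | Meldrum's acid (2,2-dimethyl-1,3-dioxane-4,6-dione) | CC1(C)OC(=O)CC(=O)O1 | starting material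
15 | 5-{[5,7-dihydroxy-3-(5-hydroxy-2,2-dimethyl-2H-chromen-6-yl)-4-oxo-4H-chromen-6-yl]methylidene}-2,2-dimethyl-1,3-dioxane-4,6-dione (not isolated) | CC1(C)OC(=O)C(=Cc2c(O)cc3occ(-c4ccc5OC(C)(C)C=Cc5c4O)c(=O)c3c2O)C(=O)O1 | intermediate
16 | 5-{[5,7-dihydroxy-3-(5-hydroxy-2,2-dimethyl-2H-chromen-6-yl)-4-oxo-4H-chromen-6-yl]methyl}-2,2-dimethyl-1,3-dioxane-4,6-dione (not isolated) | CC1(C)OC(=O)C(Cc2c(O)cc3occ(-c4ccc5OC(C)(C)C=Cc5c4O)c(=O)c3c2O)C(=O)O1 | intermediate
17 | 5-hydroxy-7-(5-hydroxy-2,2-dimethyl-2H-chromen-6-yl)-2,6-dioxo-3,4-dihydro-2H,6H-pyrano[3,2-g]chromene-3-carboxylic acid (racemic, not isolated) | O=C1Oc2cc3occ(-c4ccc5OC(C)(C)C=Cc5c4O)c(=O)c3c(O)c2CC1C(=O)O | intermediate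
18 | 5-hydroxy-7-(5-hydroxy-2,2-dimethyl-2H-chromen-6-yl)-3,4-dihydro-2H,6H-pyrano[3,2-g]chromene-2,6-dione (δ-lactone closed on the isoflavone 7-O, chain carbon on C6) | O=C1CCc2c(O1)cc1occ(-c3ccc4OC(C)(C)C=Cc4c3O)c(=O)c1c2O | intermediate
19 | 5,7-dihydroxy-3-(5-hydroxy-2,2-dimethyl-2H-chromen-6-yl)-6-(3-oxobutyl)-4H-chromen-4-one (not isolated) | CC(=O)CCc1c(O)cc2occ(-c3ccc4OC(C)(C)C=Cc4c3O)c(=O)c2c1O | intermediate
20 | Kanzonol T, 5,7-dihydroxy-3-(5-hydroxy-2,2-dimethyl-2H-chromen-6-yl)-6-(3-hydroxy-3-methylbutyl)-4H-chromen-4-one | CC(C)(O)CCc1c(O)cc2occ(-c3ccc4c(c3O)C=CC(C)(C)O4)c(=O)c2c1O | target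

**Step count**
Total steps: 7. Longest linear sequence: 7 (1/2 → 4 → 6 → 9 → 10 → 13 → 18 → 20; compounds 5, 11 and 14 are bought).

**Steps most likely to fail and fallbacks**

Step 5 is the riskiest. The O-vinylation is reversible and uphill until methanol is trapped, the closure is onto a formyl-deactivated ring, and C-attack on 10 would lead to a 3-arylcoumarin instead. Fallback: set out from 10 and replace 11 by the electron-richer, already homologated 5,7-dihydroxychroman-2-one F1 (from phloroglucinol and acrylic acid, Amberlyst-15, toluene, reflux). K2CO3 in MeCN, then MgCl2/Et3N at 80 °C, gives the 7-O-vinyl ether F2 and, by closure ortho to the free 5-OH, lactone 18 directly. The route is rejoined at 18 and step 6 is no longer needed; the price is that 7-OH versus 5-OH selectivity then rests on sterics alone.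

Step 6 is next. The ortho-hydroxy arylidene 15 may lactonize to the coumarin-3-carboxylic acid before hydride transfer. Fallback: set out from 13. NaBH4 (THF/EtOH, 0 °C) reduces only the aldehyde to 5,7-dihydroxy-6-(hydroxymethyl)-3-(5-hydroxy-2,2-dimethyl-2H-chromen-6-yl)-4H-chromen-4-one F3. Heating F3 with excess 2-methoxypropene in toluene (100 °C) generates the ortho-quinone methide, which is trapped by inverse-demand hetero-Diels–Alder reaction as the cyclic methyl ketal F4 (racemic ketal carbon, erased next). PPTS in wet acetone hydrolyses F4 to methyl ketone 19, where the route is rejoined; one MeMgBr addition at −78 °C then gives 20.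

Step 7 is third. Excess MeMgBr may add 1,4 or 1,2 to the chromone. Fallback: set out from 18. Me(MeO)NH·HCl/AlMe3 (CH2Cl2, 0 °C) opens the aryl lactone to the Weinreb amide F5. MeMgBr at −78 °C stops at the chelated adduct and gives 19 on work-up, where the route is rejoined; the last methyl is then added with the non-basic, ketone-selective MeTi(OiPr)3 to give 20.

**Further compounds**
F1 | step 5 | 5,7-dihydroxychroman-2-one | O=C1CCc2c(O)cc(O)cc2O1
F2 | step 5 | 3-{[(5-hydroxy-2-oxo-3,4-dihydro-2H-chromen-7-yl)oxy]methylidene}-7,7-dimethyl-3H-furo[2,3-f]chromen-2(7H)-one (7-O-vinyl ether, E/Z mixture) | O=C1CCc2c(O)cc(OC=C3C(=O)Oc4c3ccc3OC(C)(C)C=Cc43)cc2O1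
F3 | step 6 | 5,7-dihydroxy-6-(hydroxymethyl)-3-(5-hydroxy-2,2-dimethyl-2H-chromen-6-yl)-4H-chromen-4-one | OCc1c(O)cc2occ(-c3ccc4OC(C)(C)C=Cc4c3O)c(=O)c2c1O
F4 | step 6 | 5-hydroxy-7-(5-hydroxy-2,2-dimethyl-2H-chromen-6-yl)-2-methoxy-2-methyl-3,4-dihydro-2H,6H-pyrano[3,2-g]chromen-6-one (racemic cyclic methyl ketal) | COC1(C)CCc2c(O1)cc1occ(-c3ccc4OC(C)(C)C=Cc4c3O)c(=O)c1c2O
F5 | step 7 | 3-[5,7-dihydroxy-3-(5-hydroxy-2,2-dimethyl-2H-chromen-6-yl)-4-oxo-4H-chromen-6-yl]-N-methoxy-N-methylpropanamide | CON(C)C(=O)CCc1c(O)cc2occ(-c3ccc4OC(C)(C)C=Cc4c3O)c(=O)c2c1O
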